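Ring C of the flavanone is disconnected between the ketone carbon C4 and the methylene C3. The key step, a rhodium-catalysed enantioselective intramolecular hydroacylation, adds the aldehyde C–H bond of ring A across a 1,1-disubstituted enol ether; in one operation it closes ring C, creates the ketone and sets C2. Its precursor is an achiral 2-[(1-arylvinyl)oxy]benzaldehyde, in which O1 already ties ring A to the C2=C3 alkene that carries ring B (the dimethylchromene). The step exploits that C4 is an aryl ketone next to an unsubstituted C3H2, and that C2, the only stereocentre, bears O1, ring B and a single hydrogen: the pattern an anti-Markovnikov hydroacylation of C2=C3 leaves.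

Key step: step 10

Remark (flavanone numbering throughout): the sense of induction of the hydroacylation cannot be predicted with certainty; a first run settles which enantiomer of the ligand is to be used for the 2S product.

Step 1
Reactants: 1 methyl 4-hydroxybenzoate; 2 3-chloro-3-methylbut-1-yne
Product: 3 methyl 4-[(2-methylbut-3-yn-2-yl)oxy]benzoate
Conditions: K2CO3, KI, CuI (cat.), acetone, reflux
Reagents that add atoms: none
Why: Copper-assisted Williamson etherification of the phenoxide with the tertiary propargylic chloride should give the aryl 1,1-dimethylpropargyl ether, the methyl ester being inert to carbonate.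

Step 2
Reactants: 3 methyl 4-[(2-methylbut-3-yn-2-yl)oxy]benzoate
Product: 7 methyl 2,2-dimethyl-2H-chromene-6-carboxylate, via allenyl dienone 4 (not isolated), via allenyl phenol 5 (not isolated), via ortho-quinone methide 6 (not isolated)
Conditions: N,N-diethylaniline, 190 °C
Reagents that add atoms: none
Why: An aromatic propargyl Claisen rearrangement to 4, enolisation to 5, a 1,5-hydrogen shift to 6 and an oxa-6π-electrocyclisation should deliver the 2,2-dimethylchromene, the two ortho positions being equivalent.

Step 3
Reactants: 7 methyl 2,2-dimethyl-2H-chromene-6-carboxylate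
Product: 8 2,2-dimethyl-2H-chromene-6-carboxylic acid
Conditions: LiOH·H2O, THF/MeOH/H2O, 50 °C; then 1 M HCl to pH 3
Reagents that add atoms: lithium hydroxide [Li+].[OH-]
Why: Ester saponification should proceed cleanly because the chromene ether and its alkene are stable to aqueous base and to brief dilute acid.

Step 4
Reactants: 9 5-bromo-2,4-dihydroxybenzaldehyde
Product: 10 5-bromo-2-hydroxy-4-[(triisopropylsilyl)oxy]benzaldehyde
Conditions: TIPSCl, imidazole, DMF, 0 °C to rt
Reagents that add atoms: triisopropylsilyl chloride CC(C)[Si](Cl)(C(C)C)C(C)C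
Why: Regioselective O-silylation should occur at the 4-hydroxyl because the 2-hydroxyl is held in a hydrogen bond to the aldehyde and is the weaker nucleophile.

Step 5
Reactants: 10 5-bromo-2-hydroxy-4-[(triisopropylsilyl)oxy]benzaldehyde; 11 tributyl(3-methylbut-2-en-1-yl)stannane
Product: 12 2-hydroxy-5-(3-methylbut-2-en-1-yl)-4-[(triisopropylsilyl)oxy]benzaldehyde
Conditions: Pd(PPh3)4 (5 mol%), DMF, 95 °C
Reagents that add atoms: none
Why: In this Stille coupling the aryl bromide adds to zerovalent palladium and the prenyl palladium intermediate should reductively eliminate at its unhindered primary terminus to give the linear prenyl arene, the neutral conditions sparing phenol, aldehyde and silyl ether.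

Step 6
Reactants: 12 2-hydroxy-5-(3-methylbut-2-en-1-yl)-4-[(triisopropylsilyl)oxy]benzaldehyde; 8 2,2-dimethyl-2H-chromene-6-carboxylic acid
Product: 13 2-formyl-4-(3-methylbut-2-en-1-yl)-5-[(triisopropylsilyl)oxy]phenyl 2,2-dimethyl-2H-chromene-6-carboxylate
Conditions: DCC, DMAP (cat.), CH2Cl2, 0 °C to rt
Reagents that add atoms: none
Why: Steglich esterification should acylate the only free hydroxyl through the acylpyridinium species and thereby places the future C2 carbon, with ring B attached, on O1.

Step 7
Reactants: 13 2-formyl-4-(3-methylbut-2-en-1-yl)-5-[(triisopropylsilyl)oxy]phenyl 2,2-dimethyl-2H-chromene-6-carboxylate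
Product: 14 2-(dimethoxymethyl)-4-(3-methylbut-2-en-1-yl)-5-[(triisopropylsilyl)oxy]phenyl 2,2-dimethyl-2H-chromene-6-carboxylate
Conditions: HC(OMe)3, MeOH, PPTS (cat.), rt; Et3N quench
Reagents that add atoms: trimethyl orthoformate COC(OC)OC; methanol CO
Why: Acid-catalysed acetalisation with the orthoformate as water scavenger should mask the aldehyde, which would otherwise be methylenated in step 8, while aryl ester, aryl silyl ether and both alkenes tolerate the weak acid.

Step 8
Reactants: 14 2-(dimethoxymethyl)-4-(3-methylbut-2-en-1-yl)-5-[(triisopropylsilyl)oxy]phenyl 2,2-dimethyl-2H-chromene-6-carboxylate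
Product: 15 6-(1-{2-(dimethoxymethyl)-4-(3-methylbut-2-en-1-yl)-5-[(triisopropylsilyl)oxy]phenoxy}ethenyl)-2,2-dimethyl-2H-chromene
Conditions: Cp2TiMe2, toluene/THF, 70 °C, dark; filtration through basic alumina
Reagents that add atoms: dimethyltitanocene C[Ti](C)(C1C=CC=C1)C1C=CC=C1
Why: Petasis methylenation, in which thermally formed titanocene methylidene converts the aryl ester through an oxatitanacyclobutane into the aryl 1-arylvinyl ether, should be selective because the ester is the only carbonyl group and the reagent is not Lewis acidic towards the acetal.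

Step 9
Reactants: 15 6-(1-{2-(dimethoxymethyl)-4-(3-methylbut-2-en-1-yl)-5-[(triisopropylsilyl)oxy]phenoxy}ethenyl)-2,2-dimethyl-2H-chromene
Product: 16 2-{[1-(2,2-dimethyl-2H-chromen-6-yl)ethenyl]oxy}-5-(3-methylbut-2-en-1-yl)-4-[(triisopropylsilyl)oxy]benzaldehyde
Conditions: PPTS (cat.), acetone/H2O, 0 °C; NaHCO3 quench
Reagents that add atoms: water O
Why: Chemoselective acetal hydrolysis should be possible because the dimethyl acetal of this electron-rich benzaldehyde ionises far more readily than the aryl enol ether is protonated at carbon, its oxygen lone pair being delocalised into ring A.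

Step 10
Reactants: 16 2-{[1-(2,2-dimethyl-2H-chromen-6-yl)ethenyl]oxy}-5-(3-methylbut-2-en-1-yl)-4-[(triisopropylsilyl)oxy]benzaldehyde
Product: 17 (2S)-2-(2,2-dimethyl-2H-chromen-6-yl)-6-(3-methylbut-2-en-1-yl)-7-[(triisopropylsilyl)oxy]-2,3-dihydro-4H-chromen-4-one
Conditions: [Rh(cod)Cl]2 (2.5 mol%), DTBM-SEGPHOS (5.5 mol%), Na[B(3,5-(CF3)2C6H3)4] (5 mol%), THF, 60 °C
Reagents that add atoms: none
Why: Proposed new method: the aldehyde C–H bond of 16 should add oxidatively to the cationic monovalent rhodium bisphosphine complex (the ether oxygen O1 can chelate the acyl rhodium hydride and retard decarbonylation), the C2=C3 enol ether should then insert into Rh–H with hydride going to C2 and rhodium to the terminal C3, and C–C reductive elimination from the seven-membered acyl alkyl rhodacycle should form the C3–C4 bond, overall an intramolecular alkene hydroacylation. The closest known reaction type is the endo-selective, enantioselective rhodium-catalysed intramolecular hydroacylation of 1,1-disubstituted alkenes held ortho to an aromatic aldehyde by a one-atom carbon tether (2-substituted allyl arenes giving 3-substituted tetralones), of which 16 is the oxygen-tethered enol ether analogue not yet shown. Ring C is closed in a formal 6-endo-trig mode. The only new stereocentre, C2, is set in the hydride insertion under catalyst control by the two-fold symmetric bisphosphine, which distinguishes the alkene faces through the different sizes of ring B and the tethered O1, and the ligand enantiomer is chosen to give 2S. The step needs endo over exo regioselectivity (exo closure would give a 2-methyl-2-aryl-benzofuran-3-one), which the 1,1-disubstitution should secure because exo insertion creates a tertiary alkyl rhodium that would have to form a quaternary centre, while the absence of allylic hydrogens excludes alkene isomerisation. Chemoselectivity over the prenyl and chromene alkenes is secured by geometry, since neither can reach the acyl rhodium hydride intramolecularly.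

Step 11
Reactants: 17 (2S)-2-(2,2-dimethyl-2H-chromen-6-yl)-6-(3-methylbut-2-en-1-yl)-7-[(triisopropylsilyl)oxy]-2,3-dihydro-4H-chromen-4-one
Product: 18 dinklagin A, (2S)-2-(2,2-dimethyl-2H-chromen-6-yl)-7-hydroxy-6-(3-methylbut-2-en-1-yl)-2,3-dihydro-4H-chromen-4-one
Conditions: TBAF, AcOH (1:1), THF, 0 °C
Reagents that add atoms: none
Why: Fluoride-mediated desilylation of the aryl silyl ether, buffered with acetic acid so that no free phenoxide or basic fluoride can open ring C by retro-oxa-Michael reaction, should free the 7-hydroxyl without racemising C2 or touching the prenyl and chromene groups.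

Compound list
1 | methyl 4-hydroxybenzoate | COC(=O)c1ccc(O)cc1 | starting material
2 | 3-chloro-3-methylbut-1-yne | C#CC(C)(C)Cl | starting material
3 | methyl 4-[(2-methylbut-3-yn-2-yl)oxy]benzoate | COC(=O)c1ccc(OC(C)(C)C#C)cc1 | intermediate
4 | methyl 3-(3-methylbuta-1,2-dien-1-yl)-4-oxocyclohexa-1,5-diene-1-carboxylate (allenyl dienone, racemic, not isolated) | COC(=O)C1=CC(C=C=C(C)C)C(=O)C=C1 | intermediate
5 | methyl 4-hydroxy-3-(3-methylbuta-1,2-dien-1-yl)benzoate (allenyl phenol, not isolated) | COC(=O)c1ccc(O)c(C=C=C(C)C)c1 | intermediate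
6 | methyl 3-(3-methylbut-2-en-1-ylidene)-4-oxocyclohexa-1,5-diene-1-carboxylate (ortho-quinone methide, not isolated) | O=C1C=CC(C(=O)OC)=CC1=CC=C(C)C | intermediate
7 | methyl 2,2-dimethyl-2H-chromene-6-carboxylate | COC(=O)c1ccc2c(c1)C=CC(C)(C)O2 | intermediate
8 | 2,2-dimethyl-2H-chromene-6-carboxylic acid | OC(=O)c1ccc2c(c1)C=CC(C)(C)O2 | intermediate
9 | 5-bromo-2,4-dihydroxybenzaldehyde | O=Cc1cc(Br)c(O)cc1O | starting material
10 | 5-bromo-2-hydroxy-4-[(triisopropylsilyl)oxy]benzaldehyde | O=Cc1cc(Br)c(O[Si](C(C)C)(C(C)C)C(C)C)cc1O | intermediate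
11 | tributyl(3-methylbut-2-en-1-yl)stannane | CCCC[Sn](CCCC)(CCCC)CC=C(C)C | starting material
12 | 2-hydroxy-5-(3-methylbut-2-en-1-yl)-4-[(triisopropylsilyl)oxy]benzaldehyde | O=Cc1cc(CC=C(C)C)c(O[Si](C(C)C)(C(C)C)C(C)C)cc1O | intermediate
13 | 2-formyl-4-(3-methylbut-2-en-1-yl)-5-[(triisopropylsilyl)oxy]phenyl 2,2-dimethyl-2H-chromene-6-carboxylate | O=Cc1cc(CC=C(C)C)c(O[Si](C(C)C)(C(C)C)C(C)C)cc1OC(=O)c1ccc2c(c1)C=CC(C)(C)O2 | intermediate
14 | 2-(dimethoxymethyl)-4-(3-methylbut-2-en-1-yl)-5-[(triisopropylsilyl)oxy]phenyl 2,2-dimethyl-2H-chromene-6-carboxylate | COC(OC)c1cc(CC=C(C)C)c(O[Si](C(C)C)(C(C)C)C(C)C)cc1OC(=O)c1ccc2c(c1)C=CC(C)(C)O2 | intermediate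
15 | 6-(1-{2-(dimethoxymethyl)-4-(3-methylbut-2-en-1-yl)-5-[(triisopropylsilyl)oxy]phenoxy}ethenyl)-2,2-dimethyl-2H-chromene | COC(OC)c1cc(CC=C(C)C)c(O[Si](C(C)C)(C(C)C)C(C)C)cc1OC(=C)c1ccc2c(c1)C=CC(C)(C)O2 | intermediate
16 | 2-{[1-(2,2-dimethyl-2H-chromen-6-yl)ethenyl]oxy}-5-(3-methylbut-2-en-1-yl)-4-[(triisopropylsilyl)oxy]benzaldehyde | O=Cc1cc(CC=C(C)C)c(O[Si](C(C)C)(C(C)C)C(C)C)cc1OC(=C)c1ccc2c(c1)C=CC(C)(C)O2 | intermediate
17 | (2S)-2-(2,2-dimethyl-2H-chromen-6-yl)-6-(3-methylbut-2-en-1-yl)-7-[(triisopropylsilyl)oxy]-2,3-dihydro-4H-chromen-4-one | CC(C)=CCc1cc2c(cc1O[Si](C(C)C)(C(C)C)C(C)C)O[C@H](c1ccc3c(c1)C=CC(C)(C)O3)CC2=O | intermediate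
18 | dinklagin A, (2S)-2-(2,2-dimethyl-2H-chromen-6-yl)-7-hydroxy-6-(3-methylbut-2-en-1-yl)-2,3-dihydro-4H-chromen-4-one | CC(C)=CCc1cc2c(cc1O)O[C@H](c1ccc3c(c1)C=CC(C)(C)O3)CC2=O | target

Total step count: 11. Longest linear sequence: 9 steps (steps 1, 2, 3, 6, 7, 8, 9, 10, 11); the ring A branch (steps 4 and 5) joins at step 6.

Steps most likely to fail

Step 10 (labelled step). The risks are competing exo hydrometalation, decarbonylation of the acyl rhodium hydride before insertion into the electron-rich alkene, and insufficient facial discrimination in the hydride transfer. The fallback uses known chemistry, sets out from 16 and comes back at 17. A thiol-catalysed radical-chain hydroacylation (tert-dodecanethiol, 1,1'-azobis(cyclohexanecarbonitrile), chlorobenzene, 90 °C) should form the aroyl radical, which should cyclise 6-endo onto the terminal alkene carbon. The resulting benzylic α-oxy radical takes hydrogen from the thiol to give the racemic silyl flavanone F1. F1 is then resolved kinetically by asymmetric transfer hydrogenation (RuCl(p-cymene)[(R,R)-TsDPEN] or its antipode, whichever consumes the 2R ketone faster, HCO2H/Et3N, EtOAc, rt), run past half conversion. The 2R enantiomer should be reduced to the cis-flavan-4-ol F2, and the unreacted 2S ketone 17 is recovered by chromatography, at the cost of at most half of the material.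

Step 9. The risk is protonation of the enol ether at carbon and its hydrolytic cleavage competing with acetal hydrolysis. The fallback never masks the aldehyde; it sets out from 12 (with ring B taken from 7) and comes back at 16. Ester 7 is homologated with chloromethyllithium (ICH2Cl, MeLi·LiBr, THF, −78 °C) to the chloromethyl ketone F3, which NaBH4 in MeOH at 0 °C reduces to the racemic chlorohydrin F4. A Mitsunobu etherification of phenol 12 with F4 (PPh3, DIAD, toluene, 0 °C to rt) should give the racemic chloro ether F5. E2 dehydrochlorination (KOtBu, THF, −20 to 0 °C), with removal of the benzylic α-oxy hydrogen, should then give enol ether 16 under basic conditions throughout.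

Step 5. The risks are allylic transposition at palladium giving the 1,1-dimethylallyl isomer, slow oxidative addition next to the bulky silyl ether, and protodestannylation of the allylic stannane by the phenol. The fallback separates C–C coupling from installation of the trisubstituted alkene; it sets out from 10 and comes back at 12. Stille allylation with allyltributylstannane (Pd(PPh3)4, DMF, 95 °C), which has no regiochemical ambiguity, should give the allyl arene F6. Cross-metathesis of F6 with excess 2-methylbut-2-ene (second-generation Grubbs catalyst RuCl2(=CHPh)(PCy3)(H2IMes), CH2Cl2, 40 °C) should then convert the allyl group into the prenyl group of 12.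

Further compounds
F1 | step 10 | racemic 2-(2,2-dimethyl-2H-chromen-6-yl)-6-(3-methylbut-2-en-1-yl)-7-[(triisopropylsilyl)oxy]-2,3-dihydro-4H-chromen-4-one | CC(C)=CCc1cc2c(cc1O[Si](C(C)C)(C(C)C)C(C)C)OC(c1ccc3c(c1)C=CC(C)(C)O3)CC2=O
F2 | step 10 | (2R,4R)-2-(2,2-dimethyl-2H-chromen-6-yl)-6-(3-methylbut-2-en-1-yl)-7-[(triisopropylsilyl)oxy]-3,4-dihydro-2H-chromen-4-ol (cis) | CC(C)=CCc1cc2c(cc1O[Si](C(C)C)(C(C)C)C(C)C)O[C@@H](c1ccc3c(c1)C=CC(C)(C)O3)C[C@H]2O
F3 | step 9 | 2-chloro-1-(2,2-dimethyl-2H-chromen-6-yl)ethan-1-one | O=C(CCl)c1ccc2c(c1)C=CC(C)(C)O2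
F4 | step 9 | racemic 2-chloro-1-(2,2-dimethyl-2H-chromen-6-yl)ethan-1-ol | OC(CCl)c1ccc2c(c1)C=CC(C)(C)O2
F5 | step 9 | racemic 2-{[2-chloro-1-(2,2-dimethyl-2H-chromen-6-yl)ethyl]oxy}-5-(3-methylbut-2-en-1-yl)-4-[(triisopropylsilyl)oxy]benzaldehyde | O=Cc1cc(CC=C(C)C)c(O[Si](C(C)C)(C(C)C)C(C)C)cc1OC(CCl)c1ccc2c(c1)C=CC(C)(C)O2
F6 | step 5 | 2-hydroxy-5-(prop-2-en-1-yl)-4-[(triisopropylsilyl)oxy]benzaldehyde | O=Cc1cc(CC=C)c(O[Si](C(C)C)(C(C)C)C(C)C)cc1O
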